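Target in the cedar run lives 3.95 d: this is the lifetime of target, the time in which its amount falls by a factor e late in a run, read from that run's last two readings. I count turnovers, a flask's time divided by this lifetime.

| flask | starting material | remark | time |
|---|---|---|---|
| birch | 1.5 M | run made earlier |  |
| cedar | 0.75 M | run made earlier |  |
| oak | 1.1 M | run made earlier |  |
| blue | 1.5 M | everything together in a closed stirred flask, run for 4.0 d | 4.0 d |
| teal | 1.5 M | one stirred flow tank at steady state, fed with the mixture as stated, mean residence time 4.0 d |  |
| violet | 1.5 M | one stirred flow tank at steady state, fed with the mixture as stated, mean residence time 20.0 d |  |
| amber | 1.5 M | a tube with plug flow, the mixed feed as stated, residence time 4.0 d | 4.0 d |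

- birch (time / d: target / %): 0.208: 87.2; 0.333: 87.2; 0.500: 85.4; 0.833: 79.7; 1.67: 66.2; 2.50: 53.6
- cedar (time / d: target / %): 0.333: 82.7; 0.500: 83.3; 0.833: 79.0; 1.67: 66.2; 2.50: 55.1; 4.00: 37.7
- oak (time / d: target / %): 0.250: 85.2; 0.833: 79.5; 1.25: 73.0; 2.00: 60.8; 3.00: 48.4; 4.00: 37.7

(scatter of a reading: 0.3 percentage points)

1. the set-up with the highest amount of target at the outlet or at the end, in percent of the starting material put in ("none" if the first two lie within 2 percentage points) (blue / teal / violet / amber / none)
2. amount of target at the outlet or at the end, in percent of the starting material put in, blue
3. amount of target at the outlet or at the end, in percent of the starting material put in, teal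
4. amount of target at the outlet or at the end, in percent of the starting material put in, violet
5. amount of target at the outlet or at the end, in percent of the starting material put in, amber

- a species is counted by the starting material in it: one target counts as two
- the stated concentrations are those of everything mixed, before any reaction; amounts are the same in each set-up
- the earlier runs were made in a closed, stirred flask

I keep books on the starting material, counting target by the starting material in it. The first entry is what stays unreacted. If I book the 12.8% missing from target at the first birch reading as unreacted, and take the fall of starting material as second order, birch gives a rate of 32.8 /d per unit of unreacted fraction. Cedar gives 14.4 /d, so the rate is twice as high at twice the charge. On the birch rate, my steady tanks leave 8.36% unreacted in teal and 3.83% in violet.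

The second entry is surviving target, and the third is target lost. Carried back over its turnovers, the last birch reading gives 101%, close to the charge, so I open no fourth entry. Blue and amber share one history of 1.01 turnovers, and oak and cedar both read 37.7% at 4.00 d, so I book that reading as my estimate for blue and amber. A tank divides its converted share by one plus the count, which at teal's count keeps more than the closed flask's e to the minus count. I get 45.5% for teal and 15.9% for violet.

The forecast names teal, with 37.3% for blue, 46.7% for teal, 16.2% for violet and 37.3% for amber, on the ground that “first-order loss is penalised less by mixing”. My estimates differ from these: for teal mine is lower, for violet mine is lower, and for blue and amber mine is higher.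

The flask gives 37.5% in blue and 46.4% in teal, so teal stands highest.

2 starting material → target (k = 1.80 × 10⁻⁴ /M/s); target → over-reaction product (k = 2.90 × 10⁻⁶ /s) Violet's 20.0 d holds 5.06 turnovers against teal's 1.01, and its outlet carries 16.1% target with starting material at 0.0483 M. Amber, with a residence time of 4.0 d against the same mean residence time in teal, ends with 37.5% target and 62.0% over-reaction product.

(The data come from a simulation from invented constants; scatter was added.)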